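The numbers in the tables were generated by integration on assumed constants.

The unit I counted in was the half-life of a fall, not the minute, because the flask asked about is the theta flask itself, and its readings already held that clock.

in all of them: substrate 0.063 M; reagent 0.315 M

| flask | temperature | remark | time |
|---|---|---|---|
| theta | 60 °C | the very flask that is asked about, followed so far |  |
| epsilon | 45 °C | run made earlier |  |
| flask | 60 °C |  | 50 min |

| run | time / min | target / % |
|---|---|---|
| theta | 3.00 | 66 |
| theta | 5.00 | 73 |
| theta | 8.00 | 71 |
| theta | 15.0 | 65 |
| theta | 25.0 | 57 |
| theta | 40.0 | 56 |
| epsilon | 6.00 | 50 |
| epsilon | 10.0 | 66 |
| epsilon | 15.0 | 74 |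
| epsilon | 30.0 | 76 |
| epsilon | 50.0 | 72 |
| epsilon | 80.0 | 69 |

(standard deviation of a reading: 2 percentage points)

- target, in percent of the substrate first charged, at 50 min
- the option that brings most further target ("none" if no option brings more than 2 percentage points) (winter / autumn / midnight / summer / none)
- target present, with what was taken out counted in, in percent of the substrate first charged, after autumn
- target present, with what was taken out counted in, in percent of the substrate first charged, after midnight

- winter: change nothing and wait 1.5 h more
- autumn: at 50 min add reagent, 50.0 % of the amount charged, then wait 1.5 h
- midnight: at 50 min take out 90 % of the target then present, then wait 1.5 h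
- summer: at 50 min raise the temperature by 15 K, then wait 1.5 h

- percentages count the substrate that a species holds: one homo dimer counts as two
- what is taken out of target is counted as made
- steps that have been proposed: substrate + reagent <-> target; 2 substrate -> homo dimer; target <-> isomer of the product
- additions bring no volume worth counting

In the theta run target peaked and then stood near 56 %, so I took that last reading as a plateau and called the height of c(target) above it the excess:

excess at 8.00 min = 15 percentage points; at 15.0 min = 9 points

time for the excess to fall by a factor of two = 9.50 min

I called this time the relaxation half-life. Counted on from the later reading to 50 min, the excess in the theta flask came out at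

0.7 points

so I committed to about 56 % at 50 min, and winter looked useless, since that excess is less than the margin.

But the half-life rests on two readings with scatter. With the later one a standard deviation higher, the half-life stretched to 15.6 min, and the excess at 50 min became

2.3 points

which is more than the scatter of 2 points, so this doubt was not computed away: I kept about 56 % as my estimate but allowed up to 58.3 %.

A second doubt remained: the count tells when, not how high. The wait of 1.5 h spans 9.47 half-lives, and still 5.77 at the slow end, because it is much longer than the half-life. So whatever a reversible step gave back after midnight would arrive within the wait, and I favoured midnight without a height for it.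

The forecast gave 55.5 %, chose midnight, and put autumn at 57 % and midnight at 70 %, reading the curve thus: “a fast decline that stops looks like target relaxing to equilibrium with its isomer”.

The flask gave 55.3 % at 50 min, and midnight was best, bringing 22 points; autumn reached 57.4 %.

    substrate + reagent ⇌ target (K = 17.0 /M, k = 1.50 /M/min, Ea = 71.0 kJ/mol, ΔH = −50.0 kJ/mol)
    2 substrate → homo dimer (k = 1.50 × 10⁻⁴ /M/min, Ea = 88.0 kJ/mol)
    target ⇌ isomer of the product (K = 0.600, k = 0.0320 /min, Ea = 100 kJ/mol, ΔH = −20.0 kJ/mol)
    (constants at 60 °C)

The forecast and the flask parted at midnight, which reached 77.2 % against the forecast's 70 %; at 50.0 min the flask held 32.1 % of isomer of the product and also 12.6 % of substrate. The same half-life serves the same flask read at 20 min, which lies 0.526 half-lives after the later reading. The excess there shrinks to 6.2 points, which puts target at 62.2 %. That neighbouring flask gave 61.0 %.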